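You, the chemist at these four flasks, want the most target out of each one at 12 s.

    substrate ⇌ target (K1 = 0.54, k1 = 0.207 s⁻¹, Ea1 = 97.0 kJ mol⁻¹, ΔH1 = −18.0 kJ mol⁻¹)
    substrate + free catalyst ⇌ isomer of the product A + free catalyst, rate k2*[substrate]*[free catalyst] forward; the back reaction follows from the equilibrium constant (K2 = 5.9, k2 = 4.31 M⁻¹ s⁻¹, Ea2 = 56.0 kJ mol⁻¹, ΔH2 = −16.0 kJ mol⁻¹)
    substrate + free catalyst ⇌ isomer of the product B + free catalyst, rate k3*[substrate]*[free catalyst] forward; the back reaction follows from the equilibrium constant (K3 = 1.32, k3 = 72.3 M⁻¹ s⁻¹, Ea3 = 38.0 kJ mol⁻¹, ΔH3 = −49.0 kJ mol⁻¹)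
    free catalyst + impurity → spent catalyst (k4 = 57400 M⁻¹ s⁻¹, Ea4 = 10.0 kJ mol⁻¹)
    2 free catalyst ⇌ resting dimer, settled at all times (K5 = 4300 M⁻¹, ΔH5 = −37.0 kJ mol⁻¹)
    (constants at 60 °C)

the same everywhere: substrate 0.017 M; free catalyst 0.34 mM; impurity 81 µM; time 12 s

|  | temperature |
|---|---|
| Sunday's | 80 °C |
| Friday's | 20 °C |
| Thursday's | 40 °C |
| Monday's | 60 °C |

- the best flask by amount of target, in percent of the substrate charged; "all alike" if 1.5 percentage points covers them all (Sunday's / Friday's / Thursday's / Monday's / all alike)
- amount of target at the end, in percent of the substrate charged, Sunday's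
- amount of target at the end, in percent of the substrate charged, Friday's
- amount of target at the end, in percent of the substrate charged, Thursday's
- amount of target at the end, in percent of the substrate charged, Monday's

- a step written with two of one species runs at k times the square of its concentration and takes two of it each time
- at 60 °C the constants are as listed, elsewhere as the activation energies and enthalpies make them

- **Freeze the catalyst.** Impurity takes 23.8% of the catalyst charge, a quarter, and the rest divides between free catalyst and resting dimer. In Monday's flask the working fraction, the part of the catalyst charge that stands free once the impurity's share is taken and the dimer is at balance, is 36.7%.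
- **Why freezing is fair.** In Monday's flask, impurity at that catalyst level lasts about 0.140 s, and substrate and target relax together in 1.69 s, so the catalyst level is fixed before target has grown.
- **The drain.** The working fraction turns the step to isomer of the product B into a pseudo-first-order drain on substrate of 0.00903 s⁻¹. I drop the step to isomer of the product A, whose 4.31 M⁻¹ s⁻¹ is far below 72.3 M⁻¹ s⁻¹.
- **Turn the time.** Target in Monday's flask climbs over 1.69 s to a ceiling of 35.1%. The pool then leaks over 171 s, a much longer time. At 12 s, I reckon 32.7% of the substrate charged.
- **Turn the impurity.** In a flask like Monday's with 3.2 × 10⁻⁴ M of impurity, the working fraction falls to 5.12%. The drain weakens with it, so I reckon target at 34.7%.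
- **Turn the temperature.** From Friday's flask to Sunday's, the step to target speeds up 860 times and the step to isomer of the product B 14 times. Warming also lowers the ceiling, to 27.2% in Sunday's flask. I expect Friday's flask to stop short of its ceiling, and I commit to Monday's as the best.
- **The forecast.** It names Monday's, with 22.8% for Sunday's, 2.04% for Friday's, 19.7% for Thursday's and 32.8% for Monday's, the last just above my 32.7%. Its grounds begin: “Treat the catalyst first”.
- **The flasks.** The best is Monday's, with target at 22.8% in Sunday's, 2.04% in Friday's, 19.7% in Thursday's and 32.8% in Monday's.
- **What stands in the flask.** In Monday's flask at 12.0 s, free catalyst stands at 36.7% of its charge, the working fraction 36.7%, and the forward step to target uses substrate 23 times as fast as the forward step to isomer of the product B. Target there is 32.8% and isomer of the product B 6.97%. With 3.2 × 10⁻⁴ M of impurity, the working fraction of 5.12% stands against a free catalyst reading of 5.12%, and that flask holds target at 34.6% and isomer of the product B at 1.33%.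

The numbers of this flask are assumed; no experiment stands behind them.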